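**Plan**

1. Rings: A = 4-hydroxy-3-methoxybenzyl arene; B = 4-hydroxy-3-methoxyphenyl; C and D = benzene and dihydrofuran of the benzofuran; E = oxolane (O1, C2 aryl-bearing, C3 CH2OH-bearing, C4 carbinol, C5). Cuts, in retrosynthetic order: the protecting groups; the CH2–ring A bond at C4 of ring E (spiro-epoxide + aryl Grignard); C3–C4 and O1–C5 of ring E (keto ester + bromopyruvate annulation) and the C2/C3 hydrogens (hydrogenation); the ring C–CO/CH2 bond (Claisen); C3a–C7a and C4–C5 of ring C (pyrone–alkyne cycloaddition with CO2 loss); C2–O1 of ring D (Mitsunobu); C2–C3 of ring D (allenylzinc addition).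
2. Enabling feature: ring C is a 1,2,3,5-tetrasubstituted benzene whose neighbouring atoms C7a (oxygen) and C3a (carbon) are spanned by O1–C2–C3 of ring D. That three-atom unit can therefore tether a 3-oxy-4-methoxy-2-pyrone-6-carboxylate (future C7a, C7, C6, C5) to a terminal alkyne (future C3a, C4).
3. Forward order: hydroxypyrone and homopropargylic alcohol are joined as an ether; heating closes rings D and C in one operation; the C5 ester is extended to a β-keto ester; ring E is annulated and reduced; ring A is attached last; then deprotection.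
4. Stereochemistry: ring D C3 from (R)-glyceraldehyde acetonide (net inversion in the propargylation); ring D C2 from anti addition followed by Mitsunobu inversion (cis); ring E C4 from a cinchona-catalysed annulation; ring E C2 and C3 from hydrogen delivery to the hydroxyl face.
5. Protecting groups: the ring B phenol is carried as its dimethylcarbamate, which is electron-poor and so keeps the benzylic carbon from ionising in the Mitsunobu and thermolysis steps; LiAlH4 removes it. The ring A phenol and the ring D CH2OH are benzyl ethers, removed in one final hydrogenolysis.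

Key step: step 12

The catalyst in step 14, quinidine-derived (DHQD)2PYR or quinine-derived (DHQ)2PYR, is chosen so that the (4S) carbinol is formed.

Abbreviation used in names: DBF = (2R,3R)-3-[(benzyloxy)methyl]-2-[4-(dimethylcarbamoyloxy)-3-methoxyphenyl]-7-methoxy-2,3-dihydro-1-benzofuran-5-yl.

**Route**

Step 1
Reactants: 1 4-methoxy-6-methyl-2H-pyran-2-one
Product: 2 4-methoxy-2-oxo-2H-pyran-6-carbaldehyde
Conditions: SeO2, 1,4-dioxane, 160 °C, sealed tube
Reagents that add atoms: selenium dioxide O=[Se]=O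
Why: Riley oxidation with SeO2 attacks the 6-methyl group, which is allylic to the C5=C6 double bond and is the only activated C–H position of the pyrone, a transformation established for this substrate.

Step 2
Reactants: 2 4-methoxy-2-oxo-2H-pyran-6-carbaldehyde
Product: 3 methyl 4-methoxy-2-oxo-2H-pyran-6-carboxylate
Conditions: KHSO5 (as the triple salt 2KHSO5·KHSO4·K2SO4), MeOH, rt
Reagents that add atoms: methanol CO; potassium peroxymonosulfate [K+].[O-]S(=O)(=O)OO
Why: Oxidative esterification of an aldehyde by peroxymonosulfate in methanol proceeds through the methyl hemiacetal and its peroxy adduct under mildly acidic conditions that should leave the lactone and enol ether intact.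

Step 3
Reactants: 3 methyl 4-methoxy-2-oxo-2H-pyran-6-carboxylate
Product: 4 methyl 3-bromo-4-methoxy-2-oxo-2H-pyran-6-carboxylate
Conditions: N-bromosuccinimide, MeCN, rt
Reagents that add atoms: N-bromosuccinimide O=C1CCC(=O)N1Br
Why: Electrophilic bromination of a 4-methoxy-2-pyrone occurs at C3, the nucleophilic β-carbon of the enol ether next to the lactone carbonyl, and the C6 ester further deactivates the alternative C5 position.

Step 4
Reactants: 4 methyl 3-bromo-4-methoxy-2-oxo-2H-pyran-6-carboxylate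
Product: 6 methyl 3-hydroxy-4-methoxy-2-oxo-2H-pyran-6-carboxylate, via pinacol boronate 5 (not isolated)
Conditions: Pd(dppf)Cl2 (5 mol%), B2pin2, KOAc, 1,4-dioxane, 80 °C; then NaBO3·4H2O, THF–H2O, rt
Reagents that add atoms: sodium perborate O=BO[O-].[Na+]
Why: Miyaura borylation of the alkenyl bromide followed by perborate oxidation of the carbon–boron bond is a standard two-stage ipso-hydroxylation that avoids the strongly basic hydroxide conditions a 2-pyrone would not tolerate.

Step 5
Reactants: 7 (R)-2,2-dimethyl-1,3-dioxolane-4-carbaldehyde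
Product: 8 (S)-4-ethynyl-2,2-dimethyl-1,3-dioxolane
Conditions: dimethyl (1-diazo-2-oxopropyl)phosphonate, K2CO3, MeOH, 0 °C → rt
Reagents that add atoms: dimethyl (1-diazo-2-oxopropyl)phosphonate CC(=O)C(=[N+]=[N-])P(=O)(OC)OC
Why: The Ohira–Bestmann variant of the Seyferth–Gilbert homologation converts the aldehyde into the terminal alkyne under carbonate/methanol conditions known to preserve this α-alkoxy stereocentre (the descriptor changes from R to S only through the priority rules).

Step 6
Reactants: 8 (S)-4-ethynyl-2,2-dimethyl-1,3-dioxolane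
Product: 9 (S)-but-3-yne-1,2-diol
Conditions: 80% aq. AcOH, 40 °C
Reagents that add atoms: none
Why: Acid-catalysed hydrolysis of the isopropylidene acetal frees the 1,2-diol without touching the stereocentre or the alkyne.

Step 7
Reactants: 9 (S)-but-3-yne-1,2-diol
Product: 11 (S)-1-(benzyloxy)but-3-yn-2-ol, via stannylene acetal 10 (not isolated)
Conditions: Bu2SnO, PhMe, reflux (water removed); then BnBr, Bu4NI, 90 °C
Reagents that add atoms: benzyl bromide BrCc1ccccc1
Why: Stannylene acetal activation directs O-alkylation to the primary oxygen of a 1,2-diol, so benzyl bromide should give the primary benzyl ether selectively.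

Step 8
Reactants: 11 (S)-1-(benzyloxy)but-3-yn-2-ol
Product: 12 (S)-1-(benzyloxy)but-3-yn-2-yl methanesulfonate
Conditions: MsCl, Et3N, CH2Cl2, −40 → 0 °C
Reagents that add atoms: methanesulfonyl chloride CS(=O)(=O)Cl
Why: Sulfonylation of the secondary propargylic alcohol installs the leaving group for the propargylation without breaking any bond at the stereocentre.

Step 9
Reactants: 13 vanillin (4-hydroxy-3-methoxybenzaldehyde)
Product: 14 4-formyl-2-methoxyphenyl dimethylcarbamate
Conditions: Me2NCOCl, K2CO3, MeCN, 60 °C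
Reagents that add atoms: dimethylcarbamoyl chloride CN(C)C(=O)Cl
Why: O-Carbamoylation of the phenol installs an electron-poor, base- and heat-stable protecting group that switches off para-oxygen donation into the future benzylic centre.

Step 10
Reactants: 12 (S)-1-(benzyloxy)but-3-yn-2-yl methanesulfonate; 14 4-formyl-2-methoxyphenyl dimethylcarbamate
Product: 16 4-[(1S,2R)-2-[(benzyloxy)methyl]-1-hydroxybut-3-yn-1-yl]-2-methoxyphenyl dimethylcarbamate, via allenylzinc reagent 15 (not isolated)
Conditions: Pd(OAc)2 (5 mol%), PPh3 (5 mol%), Et2Zn (3 equiv), THF, −78 → −20 °C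
Reagents that add atoms: none
Why: In this palladium-catalysed zinc propargylation (Marshall–Tamaru type) anti SN2' oxidative addition of zerovalent palladium and transmetalation give the (P)-allenylzinc 15, which adds to the aldehyde through a cyclic SE2' transition state, so C2 arises with net inversion of the mesylate centre (R) and the chair-like arrangement with the aryl group equatorial sets the anti carbinol (1S).

Step 11
Reactants: 16 4-[(1S,2R)-2-[(benzyloxy)methyl]-1-hydroxybut-3-yn-1-yl]-2-methoxyphenyl dimethylcarbamate; 6 methyl 3-hydroxy-4-methoxy-2-oxo-2H-pyran-6-carboxylate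
Product: 17 methyl 3-{[(1R,2R)-2-[(benzyloxy)methyl]-1-[4-(dimethylcarbamoyloxy)-3-methoxyphenyl]but-3-yn-1-yl]oxy}-4-methoxy-2-oxo-2H-pyran-6-carboxylate
Conditions: PPh3, DIAD, PhMe, 0 °C → rt
Reagents that add atoms: none
Why: Mitsunobu etherification with the acidic enolic hydroxyl of pyrone 6 as pronucleophile inverts the carbinol carbon by SN2 (1S to 1R) to give the syn ether, and the carbamate on ring B disfavours competing benzylic ionisation.

Step 12
Reactants: 17 methyl 3-{[(1R,2R)-2-[(benzyloxy)methyl]-1-[4-(dimethylcarbamoyloxy)-3-methoxyphenyl]but-3-yn-1-yl]oxy}-4-methoxy-2-oxo-2H-pyran-6-carboxylate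
Product: 19 methyl (2R,3R)-3-[(benzyloxy)methyl]-2-[4-(dimethylcarbamoyloxy)-3-methoxyphenyl]-7-methoxy-2,3-dihydro-1-benzofuran-5-carboxylate, via bridged lactone cycloadduct 18 (not isolated)
Conditions: o-dichlorobenzene (0.01 M), 170 °C, sealed tube
Reagents that add atoms: none
Why: In a thermal intramolecular [4+2] cycloaddition the pyrone diene (C3–C6) adds across the tethered terminal alkyne, the inner alkyne carbon bonding to pyrone C3 (C3a–C7a) and the terminal carbon to pyrone C6 (C4–C5), to give the 2-oxabicyclo[2.2.2]octadienone 18, which loses CO2 by retro-[4+2] and aromatises. The closest known reaction type is the Diels–Alder/decarboxylation of 2-pyrones with alkynes, including tethered cases. Ring D closes as the five-membered ring of a cycloaddition whose three-atom O–C–C tether sits on the diene terminus, and ring C closes as the six-membered ring of the [4+2] and becomes aromatic on CO2 extrusion. No stereocentre is created: the bridgehead centres of 18 are destroyed on aromatisation, and C2 and C3 are carried through because no bond to them is made or broken under neutral thermolysis. The step needs regioselectivity (OMe at C7, ester at C5, H at C4 and C6), which the tether fixes by allowing only one orientation of the alkyne; the ester at pyrone C6 lowers the diene LUMO and the carbamate on ring B suppresses heterolysis of the benzylic C–O bond at this temperature.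

Step 13
Reactants: 19 methyl (2R,3R)-3-[(benzyloxy)methyl]-2-[4-(dimethylcarbamoyloxy)-3-methoxyphenyl]-7-methoxy-2,3-dihydro-1-benzofuran-5-carboxylate
Product: 20 tert-butyl 3-(DBF)-3-oxopropanoate
Conditions: tert-butyl acetate, LiN(SiMe3)2, THF, −78 → 0 °C; aq. NH4Cl
Reagents that add atoms: tert-butyl acetate CC(=O)OC(C)(C)C
Why: Crossed Claisen condensation of the aryl methyl ester with excess lithium enolate of tert-butyl acetate is driven by deprotonation of the β-keto ester formed, and the carbamate and benzyl ether are inert to the enolate at low temperature.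

Step 14
Reactants: 20 tert-butyl 3-(DBF)-3-oxopropanoate; 21 ethyl 3-bromo-2-oxopropanoate (ethyl bromopyruvate)
Product: 23 3-tert-butyl 4-ethyl (4S)-2-(DBF)-4-hydroxy-4,5-dihydrofuran-3,4-dicarboxylate, via aldol bromohydrin 22 (not isolated)
Conditions: (DHQD)2PYR or (DHQ)2PYR (10 mol%; the pseudoenantiomer that gives the drawn configuration), 1,8-bis(dimethylamino)naphthalene, THF, −78 °C
Reagents that add atoms: none
Why: The catalytic asymmetric interrupted Feist–Benary reaction joins the keto ester to the activated ketone of the bromopyruvate by a cinchona-ether-controlled aldol addition that sets the tertiary carbinol (4S), after which the enol oxygen displaces bromide (5-exo-tet) to close the hydroxydihydrofuran without dehydration.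

Step 15
Reactants: 23 3-tert-butyl 4-ethyl (4S)-2-(DBF)-4-hydroxy-4,5-dihydrofuran-3,4-dicarboxylate
Product: 24 3-tert-butyl 4-ethyl (2R,3R,4S)-2-(DBF)-4-hydroxyoxolane-3,4-dicarboxylate
Conditions: H2 (50 bar), [Ir(cod)(PCy3)(py)]PF6 (10 mol%), CH2Cl2, rt
Reagents that add atoms: none
Why: Hydroxyl-directed homogeneous hydrogenation with the cationic iridium complex delivers both hydrogens to the alkene face syn to the tertiary hydroxyl, which sets C2 (R) and C3 (R) with aryl, ester and the C4 carbon substituent all cis, and leaves the benzyl ether and benzylic C–O bonds untouched.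

Step 16
Reactants: 24 3-tert-butyl 4-ethyl (2R,3R,4S)-2-(DBF)-4-hydroxyoxolane-3,4-dicarboxylate
Product: 25 tert-butyl (2R,3R,4R)-2-(DBF)-4-hydroxy-4-(hydroxymethyl)oxolane-3-carboxylate
Conditions: LiBH4, THF, 0 °C → rt
Reagents that add atoms: none
Why: Chelation-assisted borohydride reduction is selective for the α-hydroxy ethyl ester, while the hindered tert-butyl ester and the carbamate are not reduced by LiBH4 at this temperature.

Step 17
Reactants: 25 tert-butyl (2R,3R,4R)-2-(DBF)-4-hydroxy-4-(hydroxymethyl)oxolane-3-carboxylate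
Product: 27 tert-butyl (3R,6R,7R)-6-(DBF)-1,5-dioxaspiro[2.4]heptane-7-carboxylate, via primary tosylate 26 (not isolated)
Conditions: TsCl, Et3N, Bu2SnO (2 mol%), CH2Cl2, 0 °C → rt; then K2CO3, MeOH, 0 °C
Reagents that add atoms: none
Why: Tin-catalysed sulfonylation selects the primary hydroxyl of the 1,2-diol and the tertiary alkoxide then closes the epoxide by intramolecular Williamson displacement (3-exo-tet), so the configuration of the carbinol carbon is retained.

Step 18
Reactants: 27 tert-butyl (3R,6R,7R)-6-(DBF)-1,5-dioxaspiro[2.4]heptane-7-carboxylate; 28 1-(benzyloxy)-4-bromo-2-methoxybenzene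
Product: 30 tert-butyl (2R,3R,4S)-4-[4-(benzyloxy)-3-methoxybenzyl]-2-(DBF)-4-hydroxyoxolane-3-carboxylate, via aryl Grignard reagent 29 (not isolated)
Conditions: 28, Mg, THF, rt; then CuI (10 mol%), 27, THF, −30 → 0 °C; aq. NH4Cl
Reagents that add atoms: none
Why: Copper-catalysed opening of a 2,2-disubstituted epoxide by an aryl Grignard reagent occurs by SN2 attack at the unhindered CH2 carbon, which attaches ring A and leaves the tertiary C–O bond and its configuration untouched.

Step 19
Reactants: 30 tert-butyl (2R,3R,4S)-4-[4-(benzyloxy)-3-methoxybenzyl]-2-(DBF)-4-hydroxyoxolane-3-carboxylate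
Product: 31 (3S,4R,5R)-3-[4-(benzyloxy)-3-methoxybenzyl]-5-[(2R,3R)-3-[(benzyloxy)methyl]-2-(4-hydroxy-3-methoxyphenyl)-7-methoxy-2,3-dihydro-1-benzofuran-5-yl]-4-(hydroxymethyl)oxolan-3-ol
Conditions: LiAlH4, THF, 0 → 50 °C; aq. potassium sodium tartrate
Reagents that add atoms: none
Why: LiAlH4 reduces the tert-butyl ester to the primary alcohol and cleaves the aryl dimethylcarbamate to the phenol by acyl substitution, both standard hydride reductions that do not affect benzyl ethers or the stereocentres.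

Step 20
Reactants: 31 (3S,4R,5R)-3-[4-(benzyloxy)-3-methoxybenzyl]-5-[(2R,3R)-3-[(benzyloxy)methyl]-2-(4-hydroxy-3-methoxyphenyl)-7-methoxy-2,3-dihydro-1-benzofuran-5-yl]-4-(hydroxymethyl)oxolan-3-ol
Product: 32 (3S,4R,5R)-5-[(2R,3R)-2-(4-hydroxy-3-methoxyphenyl)-3-(hydroxymethyl)-7-methoxy-2,3-dihydro-1-benzofuran-5-yl]-3-(4-hydroxy-3-methoxybenzyl)-4-(hydroxymethyl)oxolan-3-ol (CNP0284796.1)
Conditions: H2 (1 atm), 10% Pd/C, EtOAc–MeOH, rt
Reagents that add atoms: none
Why: Catalytic hydrogenolysis over Pd/C under neutral conditions removes the aryl and alkyl benzyl ethers much faster than it cleaves the cyclic benzylic ethers of rings D and E, giving the target.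

**Compound list**

1 | 4-methoxy-6-methyl-2H-pyran-2-one | COC1=CC(=O)OC(C)=C1 | starting material
2 | 4-methoxy-2-oxo-2H-pyran-6-carbaldehyde | COC1=CC(=O)OC(C=O)=C1 | intermediate
3 | methyl 4-methoxy-2-oxo-2H-pyran-6-carboxylate | COC(=O)C1=CC(OC)=CC(=O)O1 | intermediate
4 | methyl 3-bromo-4-methoxy-2-oxo-2H-pyran-6-carboxylate | COC(=O)C1=CC(OC)=C(Br)C(=O)O1 | intermediate
5 | methyl 4-methoxy-2-oxo-3-(4,4,5,5-tetramethyl-1,3,2-dioxaborolan-2-yl)-2H-pyran-6-carboxylate | COC(=O)C1=CC(OC)=C(B2OC(C)(C)C(C)(C)O2)C(=O)O1 | intermediate (not isolated)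
6 | methyl 3-hydroxy-4-methoxy-2-oxo-2H-pyran-6-carboxylate | COC(=O)C1=CC(OC)=C(O)C(=O)O1 | intermediate
7 | (R)-2,2-dimethyl-1,3-dioxolane-4-carbaldehyde | O=C[C@H]1COC(C)(C)O1 | starting material
8 | (S)-4-ethynyl-2,2-dimethyl-1,3-dioxolane | C#C[C@H]1COC(C)(C)O1 | intermediate
9 | (S)-but-3-yne-1,2-diol | C#C[C@H](O)CO | intermediate
10 | (S)-2,2-dibutyl-4-ethynyl-1,3,2-dioxastannolane | C#C[C@H]1CO[Sn](CCCC)(CCCC)O1 | intermediate (not isolated)
11 | (S)-1-(benzyloxy)but-3-yn-2-ol | C#C[C@H](O)COCc1ccccc1 | intermediate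
12 | (S)-1-(benzyloxy)but-3-yn-2-yl methanesulfonate | C#C[C@H](OS(C)(=O)=O)COCc1ccccc1 | intermediate
13 | vanillin (4-hydroxy-3-methoxybenzaldehyde) | COc1cc(C=O)ccc1O | starting material
14 | 4-formyl-2-methoxyphenyl dimethylcarbamate | COc1cc(C=O)ccc1OC(=O)N(C)C | intermediate
15 | ethyl[(P)-4-(benzyloxy)buta-1,2-dien-1-yl]zinc | CC[Zn]C([H])=[C@@]=C([H])COCc1ccccc1 | intermediate (not isolated)
16 | 4-[(1S,2R)-2-[(benzyloxy)methyl]-1-hydroxybut-3-yn-1-yl]-2-methoxyphenyl dimethylcarbamate | C#C[C@H](COCc1ccccc1)[C@@H](c1ccc(OC(=O)N(C)C)c(OC)c1)O | intermediate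
17 | methyl 3-{[(1R,2R)-2-[(benzyloxy)methyl]-1-[4-(dimethylcarbamoyloxy)-3-methoxyphenyl]but-3-yn-1-yl]oxy}-4-methoxy-2-oxo-2H-pyran-6-carboxylate | C#C[C@H](COCc1ccccc1)[C@H](c1ccc(OC(=O)N(C)C)c(OC)c1)OC1=C(OC)C=C(C(=O)OC)OC1=O | intermediate
18 | bridged lactone cycloadduct: 2-oxabicyclo[2.2.2]octa-5,7-dien-3-one formed by addition of the alkyne across pyrone C3 and C6, ring D already closed, bridgehead configuration undefined | COC(=O)C12OC(=O)C3(O[C@@H](c4ccc(OC(=O)N(C)C)c(OC)c4)[C@@H](COCc4ccccc4)C3=C1)C(OC)=C2 | intermediate (not isolated)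
19 | methyl (2R,3R)-3-[(benzyloxy)methyl]-2-[4-(dimethylcarbamoyloxy)-3-methoxyphenyl]-7-methoxy-2,3-dihydro-1-benzofuran-5-carboxylate | COC(=O)c1cc(OC)c2c(c1)[C@H](COCc1ccccc1)[C@H](c1ccc(OC(=O)N(C)C)c(OC)c1)O2 | intermediate
20 | tert-butyl 3-(DBF)-3-oxopropanoate | CC(C)(C)OC(=O)CC(=O)c1cc(OC)c2c(c1)[C@H](COCc1ccccc1)[C@H](c1ccc(OC(=O)N(C)C)c(OC)c1)O2 | intermediate
21 | ethyl 3-bromo-2-oxopropanoate | CCOC(=O)C(=O)CBr | starting material
22 | 4-tert-butyl 1-ethyl (2R)-2-(bromomethyl)-3-(DBF-carbonyl)-2-hydroxybutanedioate (C3 epimers) | CCOC(=O)[C@@](O)(CBr)C(C(=O)OC(C)(C)C)C(=O)c1cc(OC)c2c(c1)[C@H](COCc1ccccc1)[C@H](c1ccc(OC(=O)N(C)C)c(OC)c1)O2 | intermediate (not isolated)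
23 | 3-tert-butyl 4-ethyl (4S)-2-(DBF)-4-hydroxy-4,5-dihydrofuran-3,4-dicarboxylate | CCOC(=O)[C@@]1(O)COC(c2cc(OC)c3c(c2)[C@H](COCc2ccccc2)[C@H](c2ccc(OC(=O)N(C)C)c(OC)c2)O3)=C1C(=O)OC(C)(C)C | intermediate
24 | 3-tert-butyl 4-ethyl (2R,3R,4S)-2-(DBF)-4-hydroxyoxolane-3,4-dicarboxylate | CCOC(=O)[C@@]1(O)CO[C@@H](c2cc(OC)c3c(c2)[C@H](COCc2ccccc2)[C@H](c2ccc(OC(=O)N(C)C)c(OC)c2)O3)[C@H]1C(=O)OC(C)(C)C | intermediate
25 | tert-butyl (2R,3R,4R)-2-(DBF)-4-hydroxy-4-(hydroxymethyl)oxolane-3-carboxylate | OC[C@@]1(O)CO[C@@H](c2cc(OC)c3c(c2)[C@H](COCc2ccccc2)[C@H](c2ccc(OC(=O)N(C)C)c(OC)c2)O3)[C@H]1C(=O)OC(C)(C)C | intermediate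
26 | tert-butyl (2R,3R,4S)-2-(DBF)-4-hydroxy-4-{[(4-methylbenzenesulfonyl)oxy]methyl}oxolane-3-carboxylate | Cc1ccc(cc1)S(=O)(=O)OC[C@@]1(O)CO[C@@H](c2cc(OC)c3c(c2)[C@H](COCc2ccccc2)[C@H](c2ccc(OC(=O)N(C)C)c(OC)c2)O3)[C@H]1C(=O)OC(C)(C)C | intermediate (not isolated)
27 | tert-butyl (3R,6R,7R)-6-(DBF)-1,5-dioxaspiro[2.4]heptane-7-carboxylate | C1[C@@]2(O1)CO[C@@H](c3cc(OC)c4c(c3)[C@H](COCc3ccccc3)[C@H](c3ccc(OC(=O)N(C)C)c(OC)c3)O4)[C@H]2C(=O)OC(C)(C)C | intermediate
28 | 1-(benzyloxy)-4-bromo-2-methoxybenzene | COc1cc(Br)ccc1OCc1ccccc1 | starting material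
29 | [4-(benzyloxy)-3-methoxyphenyl]magnesium bromide | COc1cc([Mg]Br)ccc1OCc1ccccc1 | intermediate (not isolated)
30 | tert-butyl (2R,3R,4S)-4-[4-(benzyloxy)-3-methoxybenzyl]-2-(DBF)-4-hydroxyoxolane-3-carboxylate | COc1cc(C[C@@]2(O)CO[C@@H](c3cc(OC)c4c(c3)[C@H](COCc3ccccc3)[C@H](c3ccc(OC(=O)N(C)C)c(OC)c3)O4)[C@H]2C(=O)OC(C)(C)C)ccc1OCc1ccccc1 | intermediate
31 | (3S,4R,5R)-3-[4-(benzyloxy)-3-methoxybenzyl]-5-[(2R,3R)-3-[(benzyloxy)methyl]-2-(4-hydroxy-3-methoxyphenyl)-7-methoxy-2,3-dihydro-1-benzofuran-5-yl]-4-(hydroxymethyl)oxolan-3-ol | COc1cc(C[C@@]2(O)CO[C@@H](c3cc(OC)c4c(c3)[C@H](COCc3ccccc3)[C@H](c3ccc(O)c(OC)c3)O4)[C@H]2CO)ccc1OCc1ccccc1 | intermediate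
32 | (3S,4R,5R)-5-[(2R,3R)-2-(4-hydroxy-3-methoxyphenyl)-3-(hydroxymethyl)-7-methoxy-2,3-dihydro-1-benzofuran-5-yl]-3-(4-hydroxy-3-methoxybenzyl)-4-(hydroxymethyl)oxolan-3-ol | COc1cc(C[C@@]2(O)CO[C@@H](c3cc(OC)c4c(c3)[C@H](CO)[C@H](c3ccc(O)c(OC)c3)O4)[C@H]2CO)ccc1O | target

**Count and risks**

Total step count: 20. Longest linear sequence: 15 steps (steps 5–8, 10–12 and 13–20, from 7).

Steps most likely to fail:

Step 12. At the temperature an unactivated terminal alkyne needs, heterolysis of the benzylic C–O bond or decomposition of the pyrone may outrun the cycloaddition. The fallback sets out from 17. The terminal alkyne is brominated (N-bromosuccinimide, AgNO3 cat., acetone, rt) to the 1-bromoalkyne F1. The halogen lowers the alkyne LUMO, so the intramolecular cycloaddition and CO2 loss should proceed at a lower temperature and give the 4-bromodihydrobenzofuran ester F2. Palladium-catalysed transfer hydrodebromination (Pd(OAc)2, PPh3, HCO2H, Et3N, DMF, 80 °C) then removes the bromine and comes back to the route at 19.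

Step 15. The tetrasubstituted donor–acceptor alkene may fail to turn over on the iridium complex, or hydrogen may be delivered from the face of the C4 ester if that carbonyl competes as the directing group. The fallback sets out from 23. The ethyl ester is reduced first (LiBH4, THF, 0 °C) to the dihydrofuran diol F3, and the primary hydroxyl is silylated (tert-butyldiphenylsilyl chloride, imidazole, DMF) to the silyl ether F4. The bulky silyloxymethyl group then shields one face and only the tertiary hydroxyl remains as a binding site, so heterogeneous hydrogenation (H2, 4 bar, Rh/Al2O3, EtOAc) should add from the hydroxyl face and give the oxolane silyl ether F5. Desilylation (Bu4NF, THF) comes back to the route at 25.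

Step 11. The bulky pyronate may attack the hindered alkoxyphosphonium ion too slowly, so that elimination to the enyne or loss of clean inversion takes over. The fallback sets out from 16 and separates activation from displacement. The alcohol is converted with retention into the benzylic mesylate F6 (MsCl, Et3N, CH2Cl2, −40 °C), which the carbamate on ring B should make stable enough to handle cold. The caesium salt of 6 (Cs2CO3, DMF, 0 °C) then displaces it by SN2 with inversion at a high concentration of free nucleophile, coming back to the route at 17.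

Further compounds
F1 | step 12 | methyl 3-{[(1R,2R)-2-[(benzyloxy)methyl]-4-bromo-1-[4-(dimethylcarbamoyloxy)-3-methoxyphenyl]but-3-yn-1-yl]oxy}-4-methoxy-2-oxo-2H-pyran-6-carboxylate | BrC#C[C@H](COCc1ccccc1)[C@H](c1ccc(OC(=O)N(C)C)c(OC)c1)OC1=C(OC)C=C(C(=O)OC)OC1=O
F2 | step 12 | methyl (2R,3R)-3-[(benzyloxy)methyl]-4-bromo-2-[4-(dimethylcarbamoyloxy)-3-methoxyphenyl]-7-methoxy-2,3-dihydro-1-benzofuran-5-carboxylate | COC(=O)c1cc(OC)c2c(c1Br)[C@H](COCc1ccccc1)[C@H](c1ccc(OC(=O)N(C)C)c(OC)c1)O2
F3 | step 15 | tert-butyl (4R)-2-(DBF)-4-hydroxy-4-(hydroxymethyl)-4,5-dihydrofuran-3-carboxylate | OC[C@@]1(O)COC(c2cc(OC)c3c(c2)[C@H](COCc2ccccc2)[C@H](c2ccc(OC(=O)N(C)C)c(OC)c2)O3)=C1C(=O)OC(C)(C)C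
F4 | step 15 | tert-butyl (4S)-4-{[(tert-butyldiphenylsilyl)oxy]methyl}-2-(DBF)-4-hydroxy-4,5-dihydrofuran-3-carboxylate | CC(C)(C)[Si](c1ccccc1)(c1ccccc1)OC[C@@]1(O)COC(c2cc(OC)c3c(c2)[C@H](COCc2ccccc2)[C@H](c2ccc(OC(=O)N(C)C)c(OC)c2)O3)=C1C(=O)OC(C)(C)C
F5 | step 15 | tert-butyl (2R,3R,4S)-4-{[(tert-butyldiphenylsilyl)oxy]methyl}-2-(DBF)-4-hydroxyoxolane-3-carboxylate | CC(C)(C)[Si](c1ccccc1)(c1ccccc1)OC[C@@]1(O)CO[C@@H](c2cc(OC)c3c(c2)[C@H](COCc2ccccc2)[C@H](c2ccc(OC(=O)N(C)C)c(OC)c2)O3)[C@H]1C(=O)OC(C)(C)C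
F6 | step 11 | 4-[(1S,2R)-2-[(benzyloxy)methyl]-1-(methanesulfonyloxy)but-3-yn-1-yl]-2-methoxyphenyl dimethylcarbamate | C#C[C@H](COCc1ccccc1)[C@@H](c1ccc(OC(=O)N(C)C)c(OC)c1)OS(C)(=O)=O
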